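A direct plan would build ring A first: 3-[(4-methoxybenzyl)oxy]cyclobut-2-en-1-one A1 and triisopropyl[(5-methylhex-4-en-1-yn-1-yl)oxy]silane A2 would be heated to the benzannulated phenol A3, whose three ring oxygens are told apart by a 4-methoxybenzyl and a triisopropylsilyl group.
The acetyl group would follow in three operations (ortho-formylation, methyl Grignard addition, oxidation) to acetophenone A4, and the ketene dithioacetal method would close ring C as the 2-(methylsulfanyl)chromone A5.
Oxidation to sulfoxide A6, displacement by the aryl oxide of 4-methoxyphenol A7 and two deprotections would finish.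
Weak step 1: the formylation, Grignard addition and reoxidation, a three-step redox detour that builds nothing but a C-acetyl group.
Weak step 2: the peracid oxidation of sulfide A5 beside the trisubstituted prenyl alkene, followed by two separate deprotections on a chromone whose C2 is open to nucleophiles, all after about ten linear steps.
Weak step 3: the benzannulation to A3, which rests on thermal opening of a 3-alkoxycyclobutenone to a ketene that can also acylate the phenol it makes, while the whole linear sequence and both protecting groups depend on it.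

**Retrosynthetic overview**
Ring C (O1, C2, C3, C4, C4a, C8a) is made first and ring A (C4a, C5, C6, C7, C8, C8a) last; C2 is a vinylogous carbonate carbon (O1–C2(OAr)=C3–C4=O), at the carboxylic acid level, which is what the oxygen-bearing carbon of an ynol ether delivers.
Key disconnection: C3–C4 and O1–C2, formed together in a hetero-(4+2) cycloaddition of an acylketene (C4, C4a, C8a, with C8 and the prenyl group already attached) with 4-methoxyphenoxyacetylene (C2, C3 and the aryloxy group), with no sulfur and no displacement at C2.
Ring A, an acylphloroglucinol (oxygen on C5, C7, C8a), is then annulated in the polyketide manner: a malonyl unit (C5, C6, C7) is joined at C7–C8 by lateral C-acylation, and a second acylketene closes C4a–C5 and aromatises to the free 5,7-diol.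
C8 carries the prenyl group before either ring exists and is bonded to the future C8a, so the 6- versus 8-prenyl question, all protecting groups, the acetyl redox detour and every oxidant are designed out.

Key step: step 4

Assumption: tert-butyl 3-chloro-3-oxopropanoate (12) is taken as a purchased, cold-stored reagent, and the terminal ynol ether 5 is handled only as a cold solution and used within a day, since such alkynes oligomerise when neat.

Step 1
Reactants: 1 4-methoxyphenol; 2 trichloroethylene
Product: 3 (E)-1-[(1,2-dichloroethenyl)oxy]-4-methoxybenzene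
Conditions: K2CO3 (1.5 equiv), 2 (1.3 equiv), DMF, 70 °C
Reagents that add atoms: none
Why: Base-mediated vinylation of a phenol with trichloroethylene (elimination to dichloroacetylene, then anti addition of the phenoxide) is the standard entry to aryl (E)-1,2-dichlorovinyl ethers, and the alkene geometry is lost in step 2.

Step 2
Reactants: 3 (E)-1-[(1,2-dichloroethenyl)oxy]-4-methoxybenzene
Product: 5 1-(ethynyloxy)-4-methoxybenzene, via lithium (4-methoxyphenoxy)ethynide 4 (not isolated)
Conditions: n-BuLi (2.2 equiv), Et2O, −78 to −40 °C; H2O, −78 °C; dried, exchanged into toluene below 20 °C, stored at −20 °C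
Reagents that add atoms: none
Why: Two equivalents of n-BuLi convert a 1,2-dichlorovinyl ether into the lithium alkynide (deprotonation, loss of LiCl to the chloroalkyne, chlorine–lithium exchange), and cold protonation gives the terminal aryl ynol ether.

Step 3
Reactants: 6 2,2,6-trimethyl-4H-1,3-dioxin-4-one; 7 1-bromo-3-methylbut-2-ene
Product: 9 2,2-dimethyl-6-(4-methylpent-3-en-1-yl)-4H-1,3-dioxin-4-one, via lithium dienolate 8 (not isolated)
Conditions: LiN(iPr)2 (1.1 equiv), THF, −78 °C; 7 (1.2 equiv), DMPU, −78 to −20 °C
Reagents that add atoms: none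
Why: γ-Alkylation of the lithium dienolate of the dioxinone with an allylic bromide is the usual way to extend its C6 side chain, and it places the prenyl group on the carbon that becomes C8.

Step 4
Reactants: 9 2,2-dimethyl-6-(4-methylpent-3-en-1-yl)-4H-1,3-dioxin-4-one; 5 1-(ethynyloxy)-4-methoxybenzene
Product: 11 2-(4-methoxyphenoxy)-6-(4-methylpent-3-en-1-yl)-4H-pyran-4-one, via acylketene 10 (not isolated)
Conditions: 5 (1.5 equiv), toluene, 110 °C, slow addition of 9, N2 stream to carry off acetone
Reagents that add atoms: none
Why: Proposed new method: retro-(4+2) loss of acetone from 9 gives acylketene 10, whose cisoid O=C–C=C=O unit should act as an oxadiene toward the electron-rich triple bond of 5, so that the nucleophilic CH carbon of the ynol ether bonds to the ketene carbon (C3–C4) while the acyl oxygen bonds to the aryloxy-bearing carbon (O1–C2). Ring C thus closes in a single six-membered hetero-(4+2) event (concerted and pseudopericyclic, or 6-endo collapse of the ketene-derived enolate onto the aryloxy-stabilised vinyl cation if stepwise) and emerges directly as the 4-pyranone with the aryloxy group at C2. The closest known reactions are the cycloadditions of dioxinone-derived acylketenes with ynamines and with ketene acetals, which give 2-amino- and 2-alkoxy-4-pyranones; an aryl ynol ether is a less nucleophilic member of the same family, which is why the step is a proposal. No stereocentre is formed. The selectivity needed is (4+2) over (2+2) across the ketene C=C (the cyclobutenone so formed would open and reclose to the isomeric 4-aryloxy-2-pyranone) together with the stated orientation; the oxygen substituent polarises the alkyne in one sense only, and the acyl oxygen held next to the developing cation should capture it faster than carbon can. Slow addition keeps 10 dilute so that it meets 5 and not a second ketene, and the isolated trisubstituted alkene is too weak a partner to compete.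

Step 5
Reactants: 11 2-(4-methoxyphenoxy)-6-(4-methylpent-3-en-1-yl)-4H-pyran-4-one; 12 tert-butyl 3-chloro-3-oxopropanoate
Product: 14 tert-butyl 4-[6-(4-methoxyphenoxy)-4-oxo-4H-pyran-2-yl]-7-methyl-3-oxooct-6-enoate (racemic), via lithium dienolate 13 (not isolated)
Conditions: LiN(SiMe3)2 (2.1 equiv), THF, −78 °C; 12 (1.05 equiv), −78 to −40 °C; AcOH, −78 °C
Reagents that add atoms: none
Why: Lateral (vinylogous) deprotonation of a 6-alkyl-4-pyranone and C-acylation at the exocyclic carbon is established for 2-alkoxy-4-pyranones; the second equivalent of base takes up the acidic proton of the β-keto ester (or turns 12 into (tert-butoxycarbonyl)ketene, which the dienolate captures to the same enolate), the hindered amide leaves C2 alone at −78 °C, and the new stereocentre at the future C8 is racemic and becomes sp2 in step 6.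

Step 6
Reactants: 14 tert-butyl 4-[6-(4-methoxyphenoxy)-4-oxo-4H-pyran-2-yl]-7-methyl-3-oxooct-6-enoate
Product: 18 5,7-dihydroxy-2-(4-methoxyphenoxy)-8-(3-methylbut-2-en-1-yl)-4H-chromen-4-one (CNP0274214.0), via acylketene 15 (not isolated), via hydroxydienylketene 16 (not isolated), via cyclohexadienone 17 (not isolated)
Conditions: xylenes (0.005 M), 135 °C, N2 stream to carry off t-BuOH
Reagents that add atoms: none
Why: Thermal loss of tert-butanol from a β-keto tert-butyl ester gives acylketene 15, whose ketone enolises toward the doubly activated C8–H to hydroxydienylketene 16; 6π-electrocyclisation onto C5 of the pyranone (the ring-closing mode of ketene benzannulations and of the Gould–Jacobs cyclisation) forms C4a–C5, and tautomerisation of 17 gives ring A as the free 5,7-diol, while high dilution keeps 15 from acylating phenols of product already formed.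

**Compound list**
1 | 4-methoxyphenol | COc1ccc(O)cc1 | starting material
2 | trichloroethylene | ClC=C(Cl)Cl | starting material
3 | (E)-1-[(1,2-dichloroethenyl)oxy]-4-methoxybenzene | COc1ccc(O/C(Cl)=C\Cl)cc1 | intermediate
4 | lithium (4-methoxyphenoxy)ethynide | [Li+].[C-]#COc1ccc(OC)cc1 | intermediate
5 | 1-(ethynyloxy)-4-methoxybenzene | C#COc1ccc(OC)cc1 | intermediate
6 | 2,2,6-trimethyl-4H-1,3-dioxin-4-one | CC1=CC(=O)OC(C)(C)O1 | starting material
7 | 1-bromo-3-methylbut-2-ene | CC(C)=CCBr | starting material
8 | lithium 2,2-dimethyl-6-methylidene-6H-1,3-dioxin-4-olate | [Li+].[O-]C1=CC(=C)OC(C)(C)O1 | intermediate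
9 | 2,2-dimethyl-6-(4-methylpent-3-en-1-yl)-4H-1,3-dioxin-4-one | CC(C)=CCCC1=CC(=O)OC(C)(C)O1 | intermediate
10 | 7-methyl-3-oxoocta-1,6-dien-1-one | CC(C)=CCCC(=O)C=C=O | intermediate
11 | 2-(4-methoxyphenoxy)-6-(4-methylpent-3-en-1-yl)-4H-pyran-4-one | COc1ccc(Oc2cc(=O)cc(CCC=C(C)C)o2)cc1 | intermediate
12 | tert-butyl 3-chloro-3-oxopropanoate | CC(C)(C)OC(=O)CC(Cl)=O | starting material
13 | lithium 2-(4-methoxyphenoxy)-6-(4-methylpent-3-en-1-ylidene)-6H-pyran-4-olate (exocyclic alkene geometry not defined) | [Li+].[O-]C1=CC(=CCC=C(C)C)OC(Oc2ccc(OC)cc2)=C1 | intermediate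
14 | tert-butyl 4-[6-(4-methoxyphenoxy)-4-oxo-4H-pyran-2-yl]-7-methyl-3-oxooct-6-enoate (racemic) | CC(C)=CCC(C(=O)CC(=O)OC(C)(C)C)c1cc(=O)cc(Oc2ccc(OC)cc2)o1 | intermediate
15 | 4-[6-(4-methoxyphenoxy)-4-oxo-4H-pyran-2-yl]-7-methyl-3-oxoocta-1,6-dien-1-one (racemic) | CC(C)=CCC(C(=O)C=C=O)c1cc(=O)cc(Oc2ccc(OC)cc2)o1 | intermediate
16 | (3E)-3-hydroxy-4-[6-(4-methoxyphenoxy)-4-oxo-4H-pyran-2-yl]-7-methylocta-1,3,6-trien-1-one | O=C=C/C(O)=C(/CC=C(C)C)c1cc(=O)cc(Oc2ccc(OC)cc2)o1 | intermediate
17 | 7-hydroxy-2-(4-methoxyphenoxy)-8-(3-methylbut-2-en-1-yl)-4aH-chromene-4,5-dione (racemic) | O=C1C=C(O)C(CC=C(C)C)=C2OC(Oc3ccc(OC)cc3)=CC(=O)C12 | intermediate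
18 | 5,7-dihydroxy-2-(4-methoxyphenoxy)-8-(3-methylbut-2-en-1-yl)-4H-chromen-4-one (CNP0274214.0) | COc1ccc(Oc2cc(=O)c3c(O)cc(O)c(CC=C(C)C)c3o2)cc1 | target

Total step count: 6. Longest linear sequence: 5 steps (steps 1, 2, 4, 5, 6).

**Steps most likely to fail**

1. Step 4 (proposed new method). The terminal ynol ether may oligomerise at 110 °C faster than the ketene captures it, or the ketene may add across its C=C bond in the (2+2) sense and end in the isomeric 4-aryloxy-2-pyranone. The fallback uses known chemistry, sets out from 1 and 7 and comes back at 11. Purchased pentane-2,4-dione would be taken to its 1,3-dianion (NaH, then n-BuLi, THF), which adds to CS2 at the terminal carbon. Double S-methylation with MeI would give 1,1-bis(methylsulfanyl)hex-1-ene-3,5-dione F1, whose enol oxygen closes with loss of methanethiol to 6-methyl-2-(methylsulfanyl)-4H-pyran-4-one F2. Oxidation with mCPBA (1 equiv, −40 °C), at a stage where no alkene is present, would give 6-methyl-2-(methylsulfinyl)-4H-pyran-4-one F3. The sodium salt of 1 (NaH, THF, 0 °C) would displace the sulfinyl group by addition–elimination to give 2-(4-methoxyphenoxy)-6-methyl-4H-pyran-4-one F4. Lateral deprotonation of F4 with LiN(SiMe3)2 and alkylation with 7 would then give 11.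

2. Step 6. The acylketene may be consumed by acylation of free phenols of product already formed, or by cycloaddition to the prenyl alkene, before enolisation and ring closure take place. The fallback sets out from 14 and comes back at 18. Heating 14 in toluene at 110 °C with pentafluorophenol (3 equiv) should intercept the ketene by fast O–H addition as it forms, giving pentafluorophenyl 4-[6-(4-methoxyphenoxy)-4-oxo-4H-pyran-2-yl]-7-methyl-3-oxooct-6-enoate F5. Treatment with iPr2NEt in CH2Cl2 at 0 °C would then close ring A as an anionic Claisen-type C-acylation by C5 of the vinylogous enolate. The pentafluorophenoxide released is too weak a nucleophile to attack C2, and tautomerisation gives 18.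

3. Step 5. The dienolate may be quenched by proton transfer from the acid chloride, or acylated on the C4 oxygen instead of on the exocyclic carbon. The fallback sets out from 11 and comes back at 14. The dienolate of 11 would be acylated with N-methoxy-N-methylacetamide, whose chelated adduct neither transfers a proton nor reacts twice, to give 2-(4-methoxyphenoxy)-6-(6-methyl-2-oxohept-5-en-3-yl)-4H-pyran-4-one F6. Its dianion (LiN(SiMe3)2, 2.2 equiv; formed first at the CH between pyranone and ketone, then at the methyl group) would be carboxylated at the terminal carbon with di-tert-butyl dicarbonate to give 14.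

**Further compounds**
F1 | step 4 | 1,1-bis(methylsulfanyl)hex-1-ene-3,5-dione | CSC(SC)=CC(=O)CC(C)=O
F2 | step 4 | 6-methyl-2-(methylsulfanyl)-4H-pyran-4-one | CSc1cc(=O)cc(C)o1
F3 | step 4 | 6-methyl-2-(methylsulfinyl)-4H-pyran-4-one (racemic at sulfur) | CS(=O)c1cc(=O)cc(C)o1
F4 | step 4 | 2-(4-methoxyphenoxy)-6-methyl-4H-pyran-4-one | COc1ccc(Oc2cc(=O)cc(C)o2)cc1
F5 | step 6 | pentafluorophenyl 4-[6-(4-methoxyphenoxy)-4-oxo-4H-pyran-2-yl]-7-methyl-3-oxooct-6-enoate (racemic) | CC(C)=CCC(C(=O)CC(=O)Oc1c(F)c(F)c(F)c(F)c1F)c1cc(=O)cc(Oc2ccc(OC)cc2)o1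
F6 | step 5 | 2-(4-methoxyphenoxy)-6-(6-methyl-2-oxohept-5-en-3-yl)-4H-pyran-4-one (racemic) | CC(=O)C(CC=C(C)C)c1cc(=O)cc(Oc2ccc(OC)cc2)o1
A1 | direct plan | 3-[(4-methoxybenzyl)oxy]cyclobut-2-en-1-one | O=C1C=C(OCc2ccc(OC)cc2)C1
A2 | direct plan | triisopropyl[(5-methylhex-4-en-1-yn-1-yl)oxy]silane | CC(C)=CCC#CO[Si](C(C)C)(C(C)C)C(C)C
A3 | direct plan | 5-[(4-methoxybenzyl)oxy]-2-(3-methylbut-2-en-1-yl)-3-[(triisopropylsilyl)oxy]phenol | Oc1cc(OCc2ccc(OC)cc2)cc(O[Si](C(C)C)(C(C)C)C(C)C)c1CC=C(C)C
A4 | direct plan | 1-{2-hydroxy-6-[(4-methoxybenzyl)oxy]-3-(3-methylbut-2-en-1-yl)-4-[(triisopropylsilyl)oxy]phenyl}ethan-1-one | CC(=O)c1c(O)c(CC=C(C)C)c(O[Si](C(C)C)(C(C)C)C(C)C)cc1OCc1ccc(OC)cc1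
A5 | direct plan | 5-[(4-methoxybenzyl)oxy]-2-(methylsulfanyl)-8-(3-methylbut-2-en-1-yl)-7-[(triisopropylsilyl)oxy]-4H-chromen-4-one | CSc1cc(=O)c2c(OCc3ccc(OC)cc3)cc(O[Si](C(C)C)(C(C)C)C(C)C)c(CC=C(C)C)c2o1
A6 | direct plan | 5-[(4-methoxybenzyl)oxy]-2-(methylsulfinyl)-8-(3-methylbut-2-en-1-yl)-7-[(triisopropylsilyl)oxy]-4H-chromen-4-one (racemic at sulfur) | CS(=O)c1cc(=O)c2c(OCc3ccc(OC)cc3)cc(O[Si](C(C)C)(C(C)C)C(C)C)c(CC=C(C)C)c2o1
A7 | direct plan | 4-methoxyphenol | COc1ccc(O)cc1
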